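## Remarks

- **Locants and faces.** All bicyclic compounds keep the hydroazulene locants of the target (C1, C2, C3, C3a, C4–C8, C8a), also where a systematic name would renumber. β is the face of the C8a methyl group, α the opposite face.
- **Assumption.** Rh2(S-PTAD)4 is taken to give the (1R,2S)-cyclopropane 8, as the usual model for donor/acceptor carbenes predicts; if the sense proves opposite, Rh2(R-PTAD)4 is used and nothing else changes.

## Analysis of the target

The target 24 is a daucane-type diester: a trans-fused hydroazulene whose cyclopentane carries the C3 tertiary carbinol with its isopropyl group and the quaternary C8a methyl. Its cycloheptene carries a 4-hydroxybenzoate at C4, the C5=C6 alkene with a methyl on C6, and an acetate at C7. There are five stereocentres: C3 (R), C3a (S), C4 (S), C7 (S) and C8a (R). The C3 hydroxyl is β (cis to the angular methyl), whereas C3a–H, the C4 oxygen and the C7 oxygen are all α. So the ring fusion is trans, C3a–H and C4–O are cis, the C3 and C4 oxygens are 1,3-anti, and the C4 and C7 oxygens are cis across the ring. C3a sits between two fully substituted carbons (C3 and C8a), one of them quaternary, which makes this triad the most congested part. Both esters are allylic (ionisation, allylic transposition), two different acyl groups must go onto two secondary allylic oxygens, the phenol is free, and the tertiary alcohol is β to C4, so retro-aldol and dehydration threaten whenever C4 is a carbonyl. The strategy rests on one feature: the seven-membered ring divides into a four-carbon unit C8a=C3a–C4=C5 held on the five-membered ring and a three-carbon unit C6–C7–C8 with oxygen on C7, to be joined at C5–C6 and C8–C8a.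

## Retrosynthetic reasoning

**24 ⇒ 23.** The O–Si bond of the phenol is formed last in the retrosynthetic sense. A silyl ether on the phenol survives reduction and esterification and can be removed by buffered fluoride without touching either allylic ester.

**23 ⇒ 22.** The C7–O acyl bond is cut with inversion. Hydride should reach the C7 carbonyl from the α face, so the acetate is installed by invertive esterification of the 7β-alcohol 22. The forward step must be a clean SN2 at allylic C7.

**22 ⇒ 21 ⇒ 20.** The C7–H bond goes back to enone 21, and the C5=C6 alkene to the saturated ketone 20. C8a is quaternary, so the C7 ketone can only be desaturated towards C5; the alkene position is fixed by structure.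

**20 ⇒ 16 + 19.** The acyl–O bond at C4 is cut. In 16 the C4 hydroxyl is the only secondary one, so no differentiation is needed. Acid 19 comes from 17 through 18.

**16 ⇒ 15.** The C4–H bond is traced to the C4 ketone because the neighbouring C3 hydroxyl can deliver hydride internally. This sets C4 and leaves the C7 ketone alone, which differentiates the two oxygens.

**15 ⇒ 13 ⇒ 12.** The C4–O and C3a–H bonds go back to hydroboration of the C3a=C4 alkene of 12. The face of that addition cannot be trusted in this congested ring. The ring fusion is therefore set by equilibration at C3a once C4 is a ketone (14 to 15), so both hydroboration outcomes converge.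

**12 ⇒ 11 ⇒ 10.** The C6–H bond (loss of the ester) and the C6–CH3 bond are cut. The ester inherited from the carbene partner makes C6 the only nucleophilic carbon, so methylation is regiospecific; the ester is then removed.

**10 ⇒ 9.** The C3–isopropyl bond comes from carbonyl addition to the enone of 9. It is placed here because C7 is still masked as a silyl enol ether and the vinylogous carbonate ester is unreactive.

**9 ⇒ 4 + 7 (through 8).** C5–C6 and C8–C8a are cut. These two bonds separate the diene already sitting on the five-membered ring from a three-carbon oxygenated vinyl carbene. One catalytic step then gives the ring, the quaternary stereocentre and the C3, C6 and C7 handles. The forward reaction needs site-selective cyclopropanation of the vinyl group, cis geometry, enantiocontrol, and a Cope rearrangement.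

**4 ⇒ 2 + 3 ⇒ 1; 7 ⇒ 6 ⇒ 5.** The vinyl–ring bond of 4 is a cross-coupling bond between 2 (from 1) and 3. The diazo and silyl groups of 7 come from 5 via 6.

## Alternatives that were turned down

**Alternative 1:** The C3a–C8a bond is traced to a C4–C8a bond of a six–six skeleton made by Robinson annulation.
- *Forward key step:* a base-induced semipinacol shift. A tertiary C4 alkoxide pushes C8a from C4 to C3a while a sulfonate leaves C3a, giving A1 with the five–seven skeleton, the C4 ketone and a trans fusion.
- *For:* the migration is antiperiplanar and stereospecific, so C3a is fixed with certainty. This is stronger than the chosen route, which sets C3a by equilibration. A1 already holds the C3 carbinol and a masked C7 oxygen.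
- *Against:* the skeleton is built twice, first as a decalin and then as the hydroazulene. The six–six precursor needs its own stereocontrolled cis-diol, selective sulfonylation and two protecting groups. After A1 the same endgame remains (C4 reduction, C5=C6 desaturation, C7 reduction, acylations).
- *Comparison:* the chosen route forms the seven-membered ring, the quaternary centre and the C6/C7 functionality in one catalytic step from two two-step fragments. It gives up the stereospecific setting of C3a for that economy.

**Alternative 2:** C8–C8a and C3a–C4 are cut, both on the cyclopentane.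
- *Forward key step:* a chiral N-heterocyclic carbene–copper catalyst transfers a 1-silylvinyl group from aluminium to C8a of 1, and the aluminium enolate is trapped by aldehyde A3 to give A2.
- *For:* C8a is set by a well-understood catalytic conjugate addition to the same cheap enone 1. The enolate trap places the C3a substituent trans to the new group, so the future trans fusion is set kinetically in the same operation. This is stronger on C3a than the chosen route.
- *Against:* no ring is formed. The seven-membered ring must still be closed between C6 and C7, an entropically unfavourable medium-ring closure. A3 is configurationally labile, the aldol selectivity at C4 is uncertain, A2 is a retro-aldol-prone β-hydroxy ketone, and the C7 oxygen and C3 carbinol are still missing.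
- *Comparison:* the chosen route closes the ring in the key step, driven by strain release, with the C7 oxygen present from the start.

**Alternative 3:** The C3–C3a bond of the five-membered ring is cut.
- *Forward key step:* an intramolecular aldol. The C3a enolate of a seven-membered enone (lithium amide, then a magnesium salt) adds to a side-chain isopropyl ketone, giving A4.
- *For:* C3 and C3a are set together in one chelation-organised step. This is stronger than the chosen route, which sets them in two separate substrate-controlled events.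
- *Against:* the quaternary C8a with its keto side chain must already exist in enantiopure form on a seven-membered ring, which needs a separate desymmetrisation. Enolisation must occur at hindered C3a rather than at C5. The aldol is reversible. A4 has no oxygen at C7, so a late allylic oxidation next to the C6 methyl is needed.
- *Comparison:* the chosen route builds the seven-membered ring with its C7 oxygen and sets C8a by catalysis in the ring-forming step. It gives up the one-step setting of C3 and C3a.

Key step: step 5

## Route

Step 1
Reactants: 1 3-methylcyclopent-2-en-1-one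
Product: 2 2-iodo-3-methylcyclopent-2-en-1-one
Conditions: I2, pyridine, CH2Cl2, 0 °C → rt
Reagents that add atoms: iodine, II
Why: α-Iodination of an enone by the addition–iodination–elimination sequence (pyridine adds at C3, the enolate is iodinated, pyridine leaves); no stereocentre is formed.

Step 2
Reactants: 2 2-iodo-3-methylcyclopent-2-en-1-one; 3 potassium vinyltrifluoroborate
Product: 4 3-methyl-2-vinylcyclopent-2-en-1-one
Conditions: PdCl2(dppf) (5 mol %), Cs2CO3, THF/H2O 9:1, 70 °C
Reagents that add atoms: none
Why: Suzuki–Miyaura coupling of a 2-iodoenone with a vinyltrifluoroborate; the volatile dienone is prone to Diels–Alder dimerisation and should be used at once.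

Step 3
Reactants: 5 methyl acetoacetate
Product: 6 methyl 2-diazo-3-oxobutanoate
Conditions: 4-acetamidobenzenesulfonyl azide, Et3N, MeCN, 0 °C → rt
Reagents that add atoms: 4-acetamidobenzenesulfonyl azide, CC(=O)Nc1ccc(cc1)S(=O)(=O)N=[N+]=[N-]
Why: Regitz diazo transfer to the activated methylene of a β-keto ester.

Step 4
Reactants: 6 methyl 2-diazo-3-oxobutanoate
Product: 7 methyl 3-[(tert-butyldimethylsilyl)oxy]-2-diazobut-3-enoate
Conditions: TBSOTf, Et3N, CH2Cl2, 0 °C
Reagents that add atoms: tert-butyldimethylsilyl trifluoromethanesulfonate, CC(C)(C)[Si](C)(C)OS(=O)(=O)C(F)(F)F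
Why: O-Silylation of the acetyl enolate gives the siloxyvinyl diazoacetate, the precursor of a donor/acceptor vinyl carbene; it should be used without long storage.

Step 5
Reactants: 4 3-methyl-2-vinylcyclopent-2-en-1-one; 7 methyl 3-[(tert-butyldimethylsilyl)oxy]-2-diazobut-3-enoate
Product: 9 methyl (8aR)-7-[(tert-butyldimethylsilyl)oxy]-8a-methyl-3-oxo-1,2,3,5,8,8a-hexahydroazulene-6-carboxylate, via cis-divinylcyclopropane 8 (not isolated)
Conditions: Rh2(S-PTAD)4 (1 mol %), 2,2-dimethylbutane/PhCF3, −20 °C, slow addition of 7 (2 equiv); then toluene, 90 °C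
Reagents that add atoms: none
Why: Rh2(S-PTAD)4 decomposes 7 to a rhodium-bound donor/acceptor vinyl carbene, which cyclopropanates the terminal C4=C5 vinyl group of 4 in a concerted asynchronous step (forming C5–C6 and C4–C6) with the siloxyvinyl donor cis to the cyclopentenyl group, giving 8. On warming, 8 undergoes a Cope rearrangement through the boat transition state: C8 bonds to C8a, C4–C6 breaks, and the alkenes move to C3a=C4 and C6=C7. The closest known reaction type is the dirhodium-catalysed tandem cyclopropanation/Cope rearrangement (formal [4+3] cycloaddition) of siloxyvinyl diazoacetates with dienes. The seven-membered ring closes by a concerted, strain-driven [3,3]-sigmatropic shift of the cis-divinylcyclopropane, not by a polar cyclisation. C8a is the only stereocentre of 9; it is set by the (1R,2S) configuration of the cyclopropane, fixed by the chiral catalyst and relayed suprafacially through the boat geometry to give 8aR. The step needs site selectivity for the vinyl alkene, secured because the enone alkene is tetrasubstituted and deactivated towards the electrophilic carbene; it also needs the cis geometry, which is inherent to donor/acceptor carbenes and is the only geometry that can rearrange. The ring methyl on the reacting alkene terminus points inward in the boat and raises the Cope barrier, hence the heating; the siloxy group suppresses vinylogous reactivity of the carbene.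

Step 6
Reactants: 9 methyl (8aR)-7-[(tert-butyldimethylsilyl)oxy]-8a-methyl-3-oxo-1,2,3,5,8,8a-hexahydroazulene-6-carboxylate
Product: 10 methyl (3R,8aR)-7-[(tert-butyldimethylsilyl)oxy]-3-hydroxy-8a-methyl-3-(propan-2-yl)-1,2,3,5,8,8a-hexahydroazulene-6-carboxylate
Conditions: i-PrMgCl, CeCl3, THF, −78 °C
Reagents that add atoms: isopropylmagnesium chloride, CC(C)[Mg]Cl
Why: Organocerium 1,2-addition to the enone; attack should come from the α face because the C8a methyl stands nearly perpendicular over the β face of the five-membered ring in the boat-like seven-membered ring, while C8 lies closer to the ring plane, giving the 3R carbinol with OH cis to the methyl. The silyl enol ether masks C7, the vinylogous carbonate ester is inert at −78 °C, and cerium suppresses enolisation at the doubly allylic C5 and reduction by β-hydride transfer.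

Step 7
Reactants: 10 methyl (3R,8aR)-7-[(tert-butyldimethylsilyl)oxy]-3-hydroxy-8a-methyl-3-(propan-2-yl)-1,2,3,5,8,8a-hexahydroazulene-6-carboxylate
Product: 11 methyl (3R,8aR)-3-hydroxy-6,8a-dimethyl-7-oxo-3-(propan-2-yl)-1,2,3,5,6,7,8,8a-octahydroazulene-6-carboxylate (both C6 epimers)
Conditions: TBAF, MeI, THF, −78 → 0 °C
Reagents that add atoms: iodomethane, CI
Why: Fluoride cleaves the silyl enol ether to the ammonium enolate of the β-keto ester, which is C-methylated at C6, the only carbon between the two carbonyls, so the methyl is placed regiospecifically; the quaternary C6 forms as an epimer mixture of no consequence because the centre is removed later.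

Step 8
Reactants: 11 methyl (3R,8aR)-3-hydroxy-6,8a-dimethyl-7-oxo-3-(propan-2-yl)-1,2,3,5,6,7,8,8a-octahydroazulene-6-carboxylate
Product: 12 (3R,8aR)-3-hydroxy-6,8a-dimethyl-3-(propan-2-yl)-2,3,5,6,8,8a-hexahydroazulen-7(1H)-one (both C6 epimers)
Conditions: LiCl, H2O, DMSO, 130 °C
Reagents that add atoms: none
Why: Krapcho dealkoxycarbonylation: chloride demethylates the ester by SN2, the β-keto carboxylate loses CO2 and the enolate is protonated; the neutral medium should spare the tertiary allylic alcohol.

Step 9
Reactants: 12 (3R,8aR)-3-hydroxy-6,8a-dimethyl-3-(propan-2-yl)-2,3,5,6,8,8a-hexahydroazulen-7(1H)-one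
Product: 13 (3R,8aR)-6,8a-dimethyl-3-(propan-2-yl)decahydroazulene-3,4,7-triol (C3a–H and C4–OH cis to each other; mixture at C3a/C4, C6 and C7)
Conditions: BH3·THF (4 equiv), THF, 0 °C → rt; then NaOH, H2O2, 0 °C → rt
Reagents that add atoms: hydrogen peroxide, OO
Why: Hydroboration–oxidation: boron bonds to C4 (the less substituted carbon, remote from the carbinol) and hydrogen to C3a in a syn addition, and the excess borane also reduces the C7 ketone. The face of addition is not relied on (the β face, giving the cis-fused adduct, is expected to prevail), because C3a is corrected in step 10 and C4 is reset in steps 10 and 11.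

Step 10
Reactants: 13 (3R,8aR)-6,8a-dimethyl-3-(propan-2-yl)decahydroazulene-3,4,7-triol
Product: 15 (3R,3aR,8aR)-3-hydroxy-6,8a-dimethyl-3-(propan-2-yl)octahydroazulene-4,7-dione (trans-fused; both C6 epimers), via dione epimer mixture 14 (not isolated)
Conditions: Dess–Martin periodinane, NaHCO3, CH2Cl2, rt; then DBU (0.3 equiv), toluene, 40 °C
Reagents that add atoms: none
Why: Dess–Martin oxidation converts both secondary carbinols to ketones and leaves the tertiary alcohol (14); DBU then equilibrates C3a by enolisation. The trans fusion (3a-H α) should be favoured because it keeps C4 trans to the vicinal isopropyl group on the five-membered ring and allows a C3–OH to C4=O hydrogen bond; a mild amine base in toluene limits retro-aldol and dehydration of the β-hydroxy ketone.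

Step 11
Reactants: 15 (3R,3aR,8aR)-3-hydroxy-6,8a-dimethyl-3-(propan-2-yl)octahydroazulene-4,7-dione
Product: 16 (3R,3aS,4S,8aR)-3,4-dihydroxy-6,8a-dimethyl-3-(propan-2-yl)octahydroazulen-7(1H)-one (both C6 epimers)
Conditions: Me4NBH(OAc)3, MeCN/AcOH 1:1, −30 °C
Reagents that add atoms: none
Why: Evans–Saksena reduction: the C3 hydroxyl exchanges onto boron and delivers hydride internally to the β face of the C4 carbonyl through a six-membered transition state, giving the 1,3-anti diol with the C4 hydroxyl α (4S). The C7 ketone has no directing hydroxyl and should not be reduced by the acetoxyborohydride at this temperature; any cis-fused epimer, whose C3 hydroxyl is trans to C4, cannot deliver hydride and should react far more slowly. (3aR in 15 and 3aS in 16 are the same spatial arrangement; only the priority of C4 changes.)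

Step 12
Reactants: 17 4-hydroxybenzoic acid
Product: 19 4-{[tri(propan-2-yl)silyl]oxy}benzoic acid, via bis-silylated benzoate 18 (not isolated)
Conditions: TIPSCl (2.2 equiv), imidazole, DMF, rt; then AcOH, THF/H2O, rt
Reagents that add atoms: chlorotri(propan-2-yl)silane, CC(C)[Si](Cl)(C(C)C)C(C)C
Why: Silylation of both the phenol and the acid, then selective hydrolysis of the silyl ester, which is far more labile than the aryl silyl ether.

Step 13
Reactants: 16 (3R,3aS,4S,8aR)-3,4-dihydroxy-6,8a-dimethyl-3-(propan-2-yl)octahydroazulen-7(1H)-one; 19 4-{[tri(propan-2-yl)silyl]oxy}benzoic acid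
Product: 20 (3R,3aS,4S,8aR)-3-hydroxy-6,8a-dimethyl-7-oxo-3-(propan-2-yl)decahydroazulen-4-yl 4-{[tri(propan-2-yl)silyl]oxy}benzoate (both C6 epimers)
Conditions: DCC, DMAP, CH2Cl2, rt
Reagents that add atoms: none
Why: Steglich esterification; the C4 hydroxyl is the only secondary one and the tertiary C3 hydroxyl is inert, so no differentiation is needed. Any transannular hemiketal between the C4 hydroxyl and the C7 ketone is in equilibrium with the open hydroxy ketone, which is the form acylated.

Step 14
Reactants: 20 (3R,3aS,4S,8aR)-3-hydroxy-6,8a-dimethyl-7-oxo-3-(propan-2-yl)decahydroazulen-4-yl 4-{[tri(propan-2-yl)silyl]oxy}benzoate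
Product: 21 (3R,3aS,4S,8aR)-3-hydroxy-6,8a-dimethyl-7-oxo-3-(propan-2-yl)-1,2,3,3a,4,7,8,8a-octahydroazulen-4-yl 4-{[tri(propan-2-yl)silyl]oxy}benzoate
Conditions: IBX (2.5 equiv), DMSO, 70 °C
Reagents that add atoms: none
Why: IBX-mediated dehydrogenation of the ketone through its enol; C8a is quaternary, so the C8 side cannot be desaturated, and the endocyclic trisubstituted enone is favoured over the exocyclic methylene. Both C6 epimers converge on one enone.

Step 15
Reactants: 21 (3R,3aS,4S,8aR)-3-hydroxy-6,8a-dimethyl-7-oxo-3-(propan-2-yl)-1,2,3,3a,4,7,8,8a-octahydroazulen-4-yl 4-{[tri(propan-2-yl)silyl]oxy}benzoate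
Product: 22 (3R,3aS,4S,7R,8aR)-3,7-dihydroxy-6,8a-dimethyl-3-(propan-2-yl)-1,2,3,3a,4,7,8,8a-octahydroazulen-4-yl 4-{[tri(propan-2-yl)silyl]oxy}benzoate
Conditions: NaBH4, CeCl3·7H2O, MeOH, −78 °C
Reagents that add atoms: none
Why: Luche 1,2-reduction of the enone; hydride should arrive from the α face, anti to the C8–C8a bond and away from the pseudo-axial C8a methyl on the β face of the half-chair enone, giving the 7β-alcohol (7R). The esters and the aryl silyl ether are not touched.

Step 16
Reactants: 22 (3R,3aS,4S,7R,8aR)-3,7-dihydroxy-6,8a-dimethyl-3-(propan-2-yl)-1,2,3,3a,4,7,8,8a-octahydroazulen-4-yl 4-{[tri(propan-2-yl)silyl]oxy}benzoate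
Product: 23 (3R,3aS,4S,7S,8aR)-7-acetoxy-3-hydroxy-6,8a-dimethyl-3-(propan-2-yl)-1,2,3,3a,4,7,8,8a-octahydroazulen-4-yl 4-{[tri(propan-2-yl)silyl]oxy}benzoate
Conditions: AcOH, PPh3, DIAD, toluene, 0 °C → rt
Reagents that add atoms: acetic acid, CC(=O)O
Why: Mitsunobu esterification inverts the allylic C7 carbinol by SN2 attack of acetate from the open α face, giving the 7α-acetate (7S); the tertiary alcohol does not react.

Step 17
Reactants: 23 (3R,3aS,4S,7S,8aR)-7-acetoxy-3-hydroxy-6,8a-dimethyl-3-(propan-2-yl)-1,2,3,3a,4,7,8,8a-octahydroazulen-4-yl 4-{[tri(propan-2-yl)silyl]oxy}benzoate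
Product: 24 (3R,3aS,4S,7S,8aR)-7-acetoxy-3-hydroxy-6,8a-dimethyl-3-(propan-2-yl)-1,2,3,3a,4,7,8,8a-octahydroazulen-4-yl 4-hydroxybenzoate
Conditions: TBAF, AcOH (1:1), THF, 0 °C
Reagents that add atoms: none
Why: Buffered fluoride cleaves the aryl silyl ether (phenoxide is a good leaving group) much faster than it affects alkyl esters; the buffer prevents acyl migration and ester cleavage.

## Compound list

1 | 3-methylcyclopent-2-en-1-one | CC1=CC(=O)CC1 | starting material
2 | 2-iodo-3-methylcyclopent-2-en-1-one | CC1=C(I)C(=O)CC1 | intermediate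
3 | potassium vinyltrifluoroborate | [K+].C=C[B-](F)(F)F | starting material
4 | 3-methyl-2-vinylcyclopent-2-en-1-one | CC1=C(C=C)C(=O)CC1 | intermediate
5 | methyl acetoacetate | COC(=O)CC(C)=O | starting material
6 | methyl 2-diazo-3-oxobutanoate | COC(=O)C(=[N+]=[N-])C(C)=O | intermediate
7 | methyl 3-[(tert-butyldimethylsilyl)oxy]-2-diazobut-3-enoate | COC(=O)C(=[N+]=[N-])C(=C)O[Si](C)(C)C(C)(C)C | intermediate
8 | methyl (1R,2S)-1-{1-[(tert-butyldimethylsilyl)oxy]ethenyl}-2-(2-methyl-5-oxocyclopent-1-en-1-yl)cyclopropane-1-carboxylate (siloxyvinyl cis to cyclopentenyl) | COC(=O)[C@]1(C(=C)O[Si](C)(C)C(C)(C)C)C[C@H]1C1=C(C)CCC1=O | intermediate (not isolated)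
9 | methyl (8aR)-7-[(tert-butyldimethylsilyl)oxy]-8a-methyl-3-oxo-1,2,3,5,8,8a-hexahydroazulene-6-carboxylate | COC(=O)C1=C(O[Si](C)(C)C(C)(C)C)C[C@@]2(C)CCC(=O)C2=CC1 | intermediate
10 | methyl (3R,8aR)-7-[(tert-butyldimethylsilyl)oxy]-3-hydroxy-8a-methyl-3-(propan-2-yl)-1,2,3,5,8,8a-hexahydroazulene-6-carboxylate | COC(=O)C1=C(O[Si](C)(C)C(C)(C)C)C[C@@]2(C)CC[C@@](O)(C(C)C)C2=CC1 | intermediate
11 | methyl (3R,8aR)-3-hydroxy-6,8a-dimethyl-7-oxo-3-(propan-2-yl)-1,2,3,5,6,7,8,8a-octahydroazulene-6-carboxylate (C6 epimers) | COC(=O)C1(C)C(=O)C[C@@]2(C)CC[C@@](O)(C(C)C)C2=CC1 | intermediate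
12 | (3R,8aR)-3-hydroxy-6,8a-dimethyl-3-(propan-2-yl)-2,3,5,6,8,8a-hexahydroazulen-7(1H)-one (C6 epimers) | CC1C(=O)C[C@@]2(C)CC[C@@](O)(C(C)C)C2=CC1 | intermediate
13 | (3R,8aR)-6,8a-dimethyl-3-(propan-2-yl)decahydroazulene-3,4,7-triol (3a-H/4-OH cis; mixture at C3a/C4, C6, C7) | CC1C(O)C[C@@]2(C)CC[C@@](O)(C(C)C)C2C(O)C1 | intermediate
14 | (3R,8aR)-3-hydroxy-6,8a-dimethyl-3-(propan-2-yl)octahydroazulene-4,7-dione (C3a and C6 epimers) | CC1C(=O)C[C@@]2(C)CC[C@@](O)(C(C)C)C2C(=O)C1 | intermediate (not isolated)
15 | (3R,3aR,8aR)-3-hydroxy-6,8a-dimethyl-3-(propan-2-yl)octahydroazulene-4,7-dione (trans-fused; C6 epimers) | CC1C(=O)C[C@@]2(C)CC[C@@](O)(C(C)C)[C@@H]2C(=O)C1 | intermediate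
16 | (3R,3aS,4S,8aR)-3,4-dihydroxy-6,8a-dimethyl-3-(propan-2-yl)octahydroazulen-7(1H)-one (C6 epimers) | CC1C(=O)C[C@@]2(C)CC[C@@](O)(C(C)C)[C@@H]2[C@@H](O)C1 | intermediate
17 | 4-hydroxybenzoic acid | OC(=O)c1ccc(O)cc1 | starting material
18 | tri(propan-2-yl)silyl 4-{[tri(propan-2-yl)silyl]oxy}benzoate | CC(C)[Si](C(C)C)(C(C)C)OC(=O)c1ccc(O[Si](C(C)C)(C(C)C)C(C)C)cc1 | intermediate (not isolated)
19 | 4-{[tri(propan-2-yl)silyl]oxy}benzoic acid | CC(C)[Si](C(C)C)(C(C)C)Oc1ccc(cc1)C(O)=O | intermediate
20 | (3R,3aS,4S,8aR)-3-hydroxy-6,8a-dimethyl-7-oxo-3-(propan-2-yl)decahydroazulen-4-yl 4-{[tri(propan-2-yl)silyl]oxy}benzoate (C6 epimers) | CC1C(=O)C[C@@]2(C)CC[C@@](O)(C(C)C)[C@@H]2[C@@H](OC(=O)c2ccc(O[Si](C(C)C)(C(C)C)C(C)C)cc2)C1 | intermediate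
21 | (3R,3aS,4S,8aR)-3-hydroxy-6,8a-dimethyl-7-oxo-3-(propan-2-yl)-1,2,3,3a,4,7,8,8a-octahydroazulen-4-yl 4-{[tri(propan-2-yl)silyl]oxy}benzoate | O=C1C[C@@]2(C)CC[C@@](O)(C(C)C)[C@@H]2[C@@H](OC(=O)c2ccc(O[Si](C(C)C)(C(C)C)C(C)C)cc2)C=C1C | intermediate
22 | (3R,3aS,4S,7R,8aR)-3,7-dihydroxy-6,8a-dimethyl-3-(propan-2-yl)-1,2,3,3a,4,7,8,8a-octahydroazulen-4-yl 4-{[tri(propan-2-yl)silyl]oxy}benzoate | O[C@@H]1C[C@@]2(C)CC[C@@](O)(C(C)C)[C@@H]2[C@@H](OC(=O)c2ccc(O[Si](C(C)C)(C(C)C)C(C)C)cc2)C=C1C | intermediate
23 | (3R,3aS,4S,7S,8aR)-7-acetoxy-3-hydroxy-6,8a-dimethyl-3-(propan-2-yl)-1,2,3,3a,4,7,8,8a-octahydroazulen-4-yl 4-{[tri(propan-2-yl)silyl]oxy}benzoate | CC(=O)O[C@H]1C[C@@]2(C)CC[C@@](O)(C(C)C)[C@@H]2[C@@H](OC(=O)c2ccc(O[Si](C(C)C)(C(C)C)C(C)C)cc2)C=C1C | intermediate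
24 | (3R,3aS,4S,7S,8aR)-7-acetoxy-3-hydroxy-6,8a-dimethyl-3-(propan-2-yl)-1,2,3,3a,4,7,8,8a-octahydroazulen-4-yl 4-hydroxybenzoate | CC(=O)O[C@H]1C[C@@]2(C)CC[C@@](O)(C(C)C)[C@@H]2[C@@H](OC(=O)c2ccc(O)cc2)C=C1C | target

## Step count and least certain steps

Total: 17 steps. Longest linear sequence: 14 steps (steps 1, 2, 5–11, 13–17 from 1; the branch through steps 3 and 4 is equally long).

**Step 5 (key step).**
- *Risk:* carbene transfer to the cross-conjugated, acyl-bearing diene 4 may be inefficient, with carbene dimerisation or loss of 4 by self-dimerisation during the slow addition. At the temperature the methyl-retarded Cope step needs, reversible opening of the donor–acceptor cyclopropane may erode enantiomeric purity or leak to the trans isomer.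
- *Fallback:* separate the two events, setting out from 7 and 2. Cyclopropanation of commercial vinylboronic acid pinacol ester with 7 under the same catalyst should give the cyclopropylboronate F1 (siloxyvinyl cis to boron). Suzuki–Miyaura coupling of F1 with iodoenone 2 (PdCl2(dppf), K3PO4, THF/H2O, 60 °C; retention at the cyclopropyl carbon) then generates 8, which rearranges at the coupling temperature. The route is rejoined at 9. The same two bonds are formed by the same two events.

**Step 6.**
- *Risk:* poor facial selectivity in the carbonyl addition. The α-face preference rests on the seven-membered ring of 9 staying boat-like; a twist that makes C8 rather than the methyl pseudo-axial would reverse it, and C3 cannot be corrected later.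
- *Fallback:* place the carbinol before the key step, setting out from 4. Organocerium addition to 4 gives the racemic dienol F2, and silylation (TMSCl, imidazole) gives the silyl ether F3. The key step with 7 (C8a still catalyst-controlled) gives the bis-silyl ether F4 together with its separable C3 epimer. Treatment of F4 with TBAF (2.2 equiv) and MeI removes both silyl groups and methylates C6. The route is rejoined at 11. Half the material is lost, but C3 is then secured by separation, and the diene is electron-richer.

**Step 10.**
- *Risk:* incomplete or wrongly directed equilibration at C3a, since the trans preference rests on a modest energy difference; retro-aldol or dehydration of the β-hydroxy ketone under base is also possible.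
- *Fallback:* set C3a kinetically, setting out from 12. Silylation (TESOTf, 2,6-lutidine) gives the silyl ether F5. Hydroboration–oxidation anti to the bulky silyl ether and the angular methyl should give the diol F6 (3a-H α, 4-OH α). Dess–Martin oxidation without base gives the trans-fused dione F7, and HF·pyridine removes the silyl group. The route is rejoined at 15, and step 11 follows in its acidic, non-epimerising medium.

**Step 15 (with step 16).**
- *Risk:* hydride delivery to both faces of C7, or SN2′ substitution and elimination in the Mitsunobu step.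
- *Fallback:* reagent control, setting out from 21. Corey–Bakshi–Shibata reduction with the (R)-oxazaborolidine and BH3·SMe2 (the alkenyl side acting as the large group) should give the 7α-alcohol F8. Acetylation with retention (Ac2O, DMAP, pyridine) rejoins the route at 23.

## Further compounds

F1 | step 5 | methyl (1R,2R)-1-{1-[(tert-butyldimethylsilyl)oxy]ethenyl}-2-(4,4,5,5-tetramethyl-1,3,2-dioxaborolan-2-yl)cyclopropane-1-carboxylate | COC(=O)[C@]1(C(=C)O[Si](C)(C)C(C)(C)C)C[C@H]1B1OC(C)(C)C(C)(C)O1
F2 | step 6 | rac-3-methyl-1-(propan-2-yl)-2-vinylcyclopent-2-en-1-ol | CC(C)C1(O)CCC(C)=C1C=C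
F3 | step 6 | rac-trimethyl{[3-methyl-1-(propan-2-yl)-2-vinylcyclopent-2-en-1-yl]oxy}silane | CC(C)C1(O[Si](C)(C)C)CCC(C)=C1C=C
F4 | step 6 | methyl (3R,8aR)-7-[(tert-butyldimethylsilyl)oxy]-8a-methyl-3-(propan-2-yl)-3-[(trimethylsilyl)oxy]-1,2,3,5,8,8a-hexahydroazulene-6-carboxylate | COC(=O)C1=C(O[Si](C)(C)C(C)(C)C)C[C@@]2(C)CC[C@@](O[Si](C)(C)C)(C(C)C)C2=CC1
F5 | step 10 | (3R,8aR)-6,8a-dimethyl-3-(propan-2-yl)-3-[(triethylsilyl)oxy]-2,3,5,6,8,8a-hexahydroazulen-7(1H)-one | CC1C(=O)C[C@@]2(C)CC[C@@](O[Si](CC)(CC)CC)(C(C)C)C2=CC1
F6 | step 10 | (3R,3aS,4S,8aR)-6,8a-dimethyl-3-(propan-2-yl)-3-[(triethylsilyl)oxy]decahydroazulene-4,7-diol | CC1C(O)C[C@@]2(C)CC[C@@](O[Si](CC)(CC)CC)(C(C)C)[C@@H]2[C@@H](O)C1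
F7 | step 10 | (3R,3aR,8aR)-6,8a-dimethyl-3-(propan-2-yl)-3-[(triethylsilyl)oxy]octahydroazulene-4,7-dione | CC1C(=O)C[C@@]2(C)CC[C@@](O[Si](CC)(CC)CC)(C(C)C)[C@@H]2C(=O)C1
F8 | step 15 | (3R,3aS,4S,7S,8aR)-3,7-dihydroxy-6,8a-dimethyl-3-(propan-2-yl)-1,2,3,3a,4,7,8,8a-octahydroazulen-4-yl 4-{[tri(propan-2-yl)silyl]oxy}benzoate | O[C@H]1C[C@@]2(C)CC[C@@](O)(C(C)C)[C@@H]2[C@@H](OC(=O)c2ccc(O[Si](C(C)C)(C(C)C)C(C)C)cc2)C=C1C
A1 | alternative 1 | trans-fused 6,8a-dimethyl-3-(propan-2-yl)-3-[(triethylsilyl)oxy]octahydroazulene-4,7-dione 7-ethylene ketal | C1COC2(O1)C[C@@]3(C)CC[C@@](O[Si](CC)(CC)CC)(C(C)C)[C@@H]3C(=O)C[C@@H]2C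
A2 | alternative 2 | 2-[(Z)-1-hydroxy-3-iodobut-2-en-1-yl]-3-methyl-3-[1-(trimethylsilyl)ethenyl]cyclopentan-1-one (2,3-trans, anti aldol) | C=C([Si](C)(C)C)[C@@]1(C)CCC(=O)[C@@H]1[C@@H](O)/C=C(/C)I
A3 | alternative 2 | (Z)-3-iodobut-2-enal | O=C/C=C(/C)I
A4 | alternative 3 | trans-fused 3-hydroxy-6,8a-dimethyl-3-(propan-2-yl)-2,3,3a,7,8,8a-hexahydroazulen-4(1H)-one | C1C[C@@]2(C)CC[C@@](O)(C(C)C)[C@@H]2C(=O)C=C1C
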